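**Retrosynthetic overview**
- Both new rings – the hexasubstituted arene (ring A) and the 2,2-dimethyl-2H-pyran (ring B) – are cut in one stroke to an acyclic C-prenylated 3,5,7-triketo ester plus 3-methylbut-2-enal; the only ring bought is the 4-hydroxyphenyl group.
- Ring A closes by intramolecular aldol condensation of the ester α-carbon onto the terminal ketone, followed by aromatisation. The prenyl group already sits on the carbon between the two future phenol oxygens, so it blocks that position and steers ring B to the other ortho carbon.
- Ring B closes in the same pot: condensation of the enal at the remaining free arene carbon gives an ortho-quinone methide, which closes by oxa-6π electrocyclisation (order A then B; B-then-A via Knoevenagel first converges on the same product).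
- The triketo ester is cut at C6–C7 (polyanion Claisen with methyl 3-(4-hydroxyphenyl)propanoate), at C4–C5 (γ-acetylation) and at the prenyl–C4 bond (γ-prenylation of methyl acetoacetate).

Assumption: the target has no stereocentre and no E/Z-stereogenic double bond, so it is achiral and "single enantiomer" is met by the one constitutional isomer; no asymmetric step is needed.

**Step 1**
Reactants: 1 methyl acetoacetate (methyl 3-oxobutanoate); 2 prenyl bromide (1-bromo-3-methylbut-2-ene)
Product: 3 methyl 7-methyl-3-oxooct-6-enoate
Conditions: NaH (1.1 equiv), THF, 0 °C; n-BuLi (1.05 equiv), 0 °C; then 2 (1.0 equiv), 0 → 23 °C; aq. HCl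
Reagents that add atoms: none
Why: Huckin–Weiler dianion alkylation, in which the γ-carbanion of the acetoacetate dianion is the most nucleophilic site and displaces the primary allylic bromide by SN2, so only the terminal carbon is prenylated and no stereocentre is formed.

**Step 2**
Reactants: 3 methyl 7-methyl-3-oxooct-6-enoate; 4 N-methoxy-N-methylacetamide
Product: 5 methyl 4-(3-methylbut-2-en-1-yl)-3,5-dioxohexanoate
Conditions: 3 (1.5 equiv), LiN(iPr)2 (3.1 equiv), THF, −78 → 0 °C; then 4 (1.0 equiv), −78 → 0 °C; 1 M HCl, 0 °C
Reagents that add atoms: none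
Why: Harris-type γ-acylation (crossed Claisen) of a β-keto ester dianion by a Weinreb amide, whose chelated tetrahedral adduct prevents over-addition and releases the 1,3-diketone on acidic work-up; the new C4 centre is an enolised, configurationally labile dicarbonyl carbon that later becomes an arene carbon.

**Step 3**
Reactants: 5 methyl 4-(3-methylbut-2-en-1-yl)-3,5-dioxohexanoate; 6 methyl 3-(4-hydroxyphenyl)propanoate
Product: 7 methyl 9-(4-hydroxyphenyl)-4-(3-methylbut-2-en-1-yl)-3,5,7-trioxononanoate
Conditions: 5 (2.0 equiv), LiN(iPr)2 (6.2 equiv), THF, −78 → 0 °C; then 6 (1.0 equiv) premixed with LiN(SiMe3)2 (1.0 equiv) in THF at −78 °C; 0 °C, 2 h; cold 1 M HCl; crude 7 used at once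
Reagents that add atoms: none
Why: Harris polyanion Claisen acylation, in which the last-formed terminal methyl carbanion (C6) of the trianion is the most basic and nucleophilic site and attacks the ester, while the phenol rides through as its inert lithium phenoxide and no stereocentre of consequence is formed.

**Step 4**
Reactants: 7 methyl 9-(4-hydroxyphenyl)-4-(3-methylbut-2-en-1-yl)-3,5,7-trioxononanoate; 8 3-methylbut-2-enal (prenal)
Product: 11 methyl 7-hydroxy-5-[2-(4-hydroxyphenyl)ethyl]-2,2-dimethyl-8-(3-methylbut-2-en-1-yl)-2H-chromene-6-carboxylate, via resorcylate 9 (not isolated), via ortho-quinone methide 10 (not isolated)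
Conditions: 8 (3.0 equiv), ethylenediammonium diacetate (0.3 equiv), toluene, 4 Å molecular sieves, 23 °C, 2 h, then 110 °C, 12 h
Reagents that add atoms: none
Why: Proposed new method: the amine/acetate buffer first drives a biomimetic intramolecular aldol condensation of C2 onto the C7 ketone, and dehydration plus enolisation build ring A as resorcylate 9; the only free arene carbon of 9 (ortho to the 4-OH, the other ortho site being blocked by prenyl) then adds to the iminium ion of 8 and loses the amine to give ortho-quinone methide 10, which closes ring B by oxa-6π electrocyclisation; if Knoevenagel condensation at C6 of 7 and oxa-6π closure come first, the following aldol aromatisation gives the same product; the closest known reactions are the base-mediated aromatisation of 3,5,7-triketo esters to resorcylates and the ethylenediammonium diacetate-catalysed chromenylation of resorcinols with enals; no stereocentre is formed.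

**Compound list**
1 | methyl acetoacetate (methyl 3-oxobutanoate) | COC(=O)CC(C)=O | starting material
2 | prenyl bromide (1-bromo-3-methylbut-2-ene) | CC(C)=CCBr | starting material
3 | methyl 7-methyl-3-oxooct-6-enoate | COC(=O)CC(=O)CCC=C(C)C | intermediate
4 | N-methoxy-N-methylacetamide | CC(=O)N(C)OC | starting material
5 | methyl 4-(3-methylbut-2-en-1-yl)-3,5-dioxohexanoate (drawn as the keto form, C4 labile) | COC(=O)CC(=O)C(CC=C(C)C)C(C)=O | intermediate
6 | methyl 3-(4-hydroxyphenyl)propanoate | COC(=O)CCc1ccc(O)cc1 | starting material
7 | methyl 9-(4-hydroxyphenyl)-4-(3-methylbut-2-en-1-yl)-3,5,7-trioxononanoate (drawn as the keto form, C4 labile) | COC(=O)CC(=O)C(CC=C(C)C)C(=O)CC(=O)CCc1ccc(O)cc1 | intermediate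
8 | 3-methylbut-2-enal (prenal) | CC(C)=CC=O | starting material
9 | methyl 2,4-dihydroxy-6-[2-(4-hydroxyphenyl)ethyl]-3-(3-methylbut-2-en-1-yl)benzoate | COC(=O)c1c(O)c(CC=C(C)C)c(O)cc1CCc1ccc(O)cc1 | intermediate
10 | methyl (5Z)-2-hydroxy-6-[2-(4-hydroxyphenyl)ethyl]-3-(3-methylbut-2-en-1-yl)-5-(3-methylbut-2-en-1-ylidene)-4-oxocyclohexa-1(6),2-diene-1-carboxylate | O=C1C(CC=C(C)C)=C(O)C(C(=O)OC)=C(CCc2ccc(O)cc2)/C1=C/C=C(C)C | intermediate
11 | methyl 7-hydroxy-5-[2-(4-hydroxyphenyl)ethyl]-2,2-dimethyl-8-(3-methylbut-2-en-1-yl)-2H-chromene-6-carboxylate | COC(=O)c1c(O)c(CC=C(C)C)c2c(c1CCc1ccc(O)cc1)C=CC(C)(C)O2 | target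

**Totals and risks**
Total step count: 4. Longest linear sequence: 4 steps (1 → 3 → 5 → 7 → 11).

The three steps most likely to fail, in order of risk:

The double annulation of step 4 is the most exposed. The triketo ester may stop at the resorcylate, stray to a 4-hydroxy-2-pyranone on heating, or the enal may fail to condense at the crowded carbon next to the arylethyl chain. The fallback sets out from 7 and replaces the enal condensation by a pericyclic ring closure. Compound 7 is aromatised alone (Cs2CO3, MeOH, 23 °C, then 1 M HCl) and 9 is isolated. Its most acidic phenol, the 4-OH para to the ester, is alkylated with 3-chloro-3-methylbut-1-yne (K2CO3 1.1 equiv, KI, CuI 5 mol%, acetone, 56 °C) to the aryl propargyl ether methyl 2-hydroxy-6-[2-(4-hydroxyphenyl)ethyl]-3-(3-methylbut-2-en-1-yl)-4-[(2-methylbut-3-yn-2-yl)oxy]benzoate F1. Heating F1 (xylene, 140 °C) triggers an aryl propargyl Claisen rearrangement to the only free ortho carbon and enolisation to the ortho-allenyl phenol methyl 2,4-dihydroxy-6-[2-(4-hydroxyphenyl)ethyl]-3-(3-methylbut-2-en-1-yl)-5-(3-methylbuta-1,2-dien-1-yl)benzoate F2. A 1,5-hydrogen shift then gives 10 and oxa-6π closure brings the sequence back to the route at 11.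

The polyanion acylation of step 3 comes second. The triply charged, hindered nucleophile may simply deprotonate the enolisable ester, and the lithium phenoxide may aggregate. The fallback sets out from 2 and 6 and reverses the order of chain assembly, so that the enolisable ester meets a more reactive diketone dianion and the sluggish polyanion meets a non-enolisable electrophile. Pentane-2,4-dione is C-alkylated with 2 (K2CO3, acetone, 56 °C) to 3-(3-methylbut-2-en-1-yl)pentane-2,4-dione F3. Its dianion (LiN(iPr)2, THF, 0 °C; F3 in twofold excess) is acylated at a methyl group by the lithium phenoxide of 6 to 8-(4-hydroxyphenyl)-3-(3-methylbut-2-en-1-yl)octane-2,4,6-trione F4. The polyanion of F4 (LiN(iPr)2 4.2 equiv, THF, 0 °C) is carboxylated at the remaining methyl group with dimethyl carbonate, and acidic work-up returns to the route at 7.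

The γ-acetylation of step 2 is third. The secondary carbanion is hindered and the Weinreb amide is enolisable, so proton transfer may win. The fallback sets out from 2 and brings the whole diketo ester chain in ready-made. Dehydroacetic acid (3-acetyl-4-hydroxy-6-methyl-2H-pyran-2-one) is opened and deacetylated with Mg(OMe)2 in MeOH at reflux to methyl 3,5-dioxohexanoate F5. Its monoanion (K2CO3, acetone, 56 °C) is alkylated by 2 at C4, the carbon between the two ketones, which returns to the route at 5.

**Further compounds**
F1 | step 4 | methyl 2-hydroxy-6-[2-(4-hydroxyphenyl)ethyl]-3-(3-methylbut-2-en-1-yl)-4-[(2-methylbut-3-yn-2-yl)oxy]benzoate | COC(=O)c1c(O)c(CC=C(C)C)c(OC(C)(C)C#C)cc1CCc1ccc(O)cc1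
F2 | step 4 | methyl 2,4-dihydroxy-6-[2-(4-hydroxyphenyl)ethyl]-3-(3-methylbut-2-en-1-yl)-5-(3-methylbuta-1,2-dien-1-yl)benzoate | COC(=O)c1c(O)c(CC=C(C)C)c(O)c(C=C=C(C)C)c1CCc1ccc(O)cc1
F3 | step 3 | 3-(3-methylbut-2-en-1-yl)pentane-2,4-dione | CC(=O)C(CC=C(C)C)C(C)=O
F4 | step 3 | 8-(4-hydroxyphenyl)-3-(3-methylbut-2-en-1-yl)octane-2,4,6-trione | CC(=O)C(CC=C(C)C)C(=O)CC(=O)CCc1ccc(O)cc1
F5 | step 2 | methyl 3,5-dioxohexanoate | COC(=O)CC(=O)CC(C)=O
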